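## Retrosynthetic overview
(Target locants used throughout: C1 bears the side chain, C2 = CH, C3 = CH2, C4 = CHCl, C5 = CMe2, C6 = CHBr; side chain C1' = CHCl, C2' = CH2Br.)

1. C5–C6 bond and the only reagent-controlled stereocentre: aldehyde 1 + allene 2 (through borane 3, borinate 4 and silyl carbinol 5) ⇒ enynol 6 by asymmetric reverse prenylation.
2. Tether: 6 + acid chloride 7 ⇒ dichloroacetate 8, which already holds every carbon and both chlorine atoms of the target.
3. Key disconnection, C1–C1' and C2–C3 together with C4–Cl in one radical chain: 8 ⇒ bicyclic chlorolactone 9. The lactone ring closes first (5-exo-dig), the carbocycle second (6-endo-trig).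
4. 9 ⇒ diol 10 ⇒ enone 11 ⇒ diol 12: the two lactone C–O positions are the two future C–Br positions, and C6 is re-set from C4.
5. Target 13 ⇐ 12 by exchange of both hydroxyl groups for bromide, with inversion at C6.

Assumption: 1, 2 and 7 are bought; the facial sense of step 1 follows the usual model for Ipc2B-allyl reagents [(+)-Ipc2BH, from (−)-α-pinene, attacks the Re face of the aldehyde].

## Route

Step 1
Reactants: 1 3-(trimethylsilyl)prop-2-ynal; 2 3-methylbuta-1,2-diene
Product: 6 (3S)-4,4-dimethylhex-5-en-1-yn-3-ol, via prenylborane 3 (not isolated), via borinate 4 (not isolated), via silyl carbinol 5 (not isolated)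
Conditions: (+)-Ipc2BH, THF, −25 °C; then 1, Et2O, −78 °C; then NaOH, H2O2, MeOH, 25 °C
Reagents that add atoms: none
Why: Brown asymmetric allylboration in its reverse-prenylation form: (+)-Ipc2BH hydroborates the terminal double bond of 2 to prenylborane 3, which adds to the Re face of 1 through a chair transition state at its dimethyl-substituted carbon (borinate 4), so the quaternary C5 and the C6 carbinol centre form together, and alkaline peroxide then frees carbinol 5 and cleaves its alkynyl C–Si bond (the label of C6 changes from R in 5 to S in 6 although the centre is untouched).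

Step 2
Reactants: 6 (3S)-4,4-dimethylhex-5-en-1-yn-3-ol; 7 dichloroacetyl chloride
Product: 8 (3S)-4,4-dimethylhex-5-en-1-yn-3-yl dichloroacetate
Conditions: pyridine, DMAP (cat.), CH2Cl2, 0 °C
Reagents that add atoms: none
Why: Nucleophilic acyl substitution (O-acylation with an acid chloride under pyridine/DMAP catalysis) works even on this hindered propargylic alcohol and does not touch C6.

Step 3
Reactants: 8 (3S)-4,4-dimethylhex-5-en-1-yn-3-yl dichloroacetate
Product: 9 (3S,6S,7aR)-3,6-dichloro-7,7-dimethyl-5,6,7,7a-tetrahydro-1-benzofuran-2(3H)-one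
Conditions: CuCl (30 mol %), tris(2-pyridylmethyl)amine (30 mol %), ClCH2CH2Cl (0.01 M), 80 °C
Reagents that add atoms: none
Why: Proposed new method: an atom-transfer radical cascade in which CuCl/tris(2-pyridylmethyl)amine abstracts one chlorine of the dichloroacetate, the α-chloro ester radical closes 5-exo-dig onto the alkyne carbon bound to C6 (chlorine and the tert-alkyl arm both pseudo-equatorial in the envelope transition state, so C1'–Cl ends cis to the C5 arm and trans to C6–H), the vinyl radical at C2 then closes 6-endo-trig onto the terminal CH2 of the vinyl group (5-exo attack would have to strike the carbon next to the quaternary centre, and any 5-exo radical can still reach the six-membered radical by the known cyclopropylcarbinyl shift), and CuCl2/tris(2-pyridylmethyl)amine finally hands chlorine back to the secondary C4 radical on the ring face opposite the pseudo-axial C5 methyl, that is trans to the C6 oxygen, so that C1' (S) and C4 (S) are both set by C6, whose position in space is unchanged (its label turns from S to R only through the new priority order); the closest known reaction types are the copper-catalysed atom-transfer radical cyclization of allyl and propargyl trichloroacetates to chlorinated butyrolactones and radical enyne cascades in which a 5-exo-dig closure is followed by vinyl-radical ring closure.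

Step 4
Reactants: 9 (3S,6S,7aR)-3,6-dichloro-7,7-dimethyl-5,6,7,7a-tetrahydro-1-benzofuran-2(3H)-one
Product: 10 (1R,5S)-5-chloro-2-[(1S)-1-chloro-2-hydroxyethyl]-6,6-dimethylcyclohex-2-en-1-ol
Conditions: i-Bu2AlH (3.5 equiv), CH2Cl2, −78 to −20 °C
Reagents that add atoms: none
Why: Hydride reduction of the lactone to the diol with a Lewis-acidic, non-basic aluminium hydride at low temperature leaves both secondary chlorides and the α-chloro stereocentre untouched (no enolization, no stereocentre changed).

Step 5
Reactants: 10 (1R,5S)-5-chloro-2-[(1S)-1-chloro-2-hydroxyethyl]-6,6-dimethylcyclohex-2-en-1-ol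
Product: 11 (5S)-5-chloro-2-[(1S)-1-chloro-2-hydroxyethyl]-6,6-dimethylcyclohex-2-en-1-one
Conditions: MnO2, CH2Cl2, 25 °C
Reagents that add atoms: none
Why: Chemoselective allylic oxidation with MnO2 takes only the allylic C6 carbinol to the enone and leaves the saturated primary alcohol, which removes the C6 configuration once it has passed its chirality on to C4 and C1'.

Step 6
Reactants: 11 (5S)-5-chloro-2-[(1S)-1-chloro-2-hydroxyethyl]-6,6-dimethylcyclohex-2-en-1-one
Product: 12 (1S,5S)-5-chloro-2-[(1S)-1-chloro-2-hydroxyethyl]-6,6-dimethylcyclohex-2-en-1-ol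
Conditions: NaBH4, CeCl3·7H2O, MeOH, −78 °C
Reagents that add atoms: none
Why: Luche 1,2-reduction: hydride adds axially to the enone carbonyl on the face opposite the pseudo-axial C5 methyl (ring conformer with equatorial C4–Cl), so the new C6–OH is equatorial and cis to C4–Cl (6S).

Step 7
Reactants: 12 (1S,5S)-5-chloro-2-[(1S)-1-chloro-2-hydroxyethyl]-6,6-dimethylcyclohex-2-en-1-ol
Product: 13 (4S,6R)-6-bromo-1-[(1S)-2-bromo-1-chloroethyl]-4-chloro-5,5-dimethylcyclohex-1-ene
Conditions: PPh3, CBr4, CH2Cl2, 0 to 25 °C
Reagents that add atoms: carbon tetrabromide, BrC(Br)(Br)Br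
Why: Appel reaction on both hydroxyl groups: the primary carbinol gives the CH2Br group, and the equatorial allylic C6 oxygen is displaced by bromide with inversion (axial entry, anti to the pseudo-axial C5 methyl), which sets (6R) with bromine trans to the C4 chlorine.

## Compound list

1 | 3-(trimethylsilyl)prop-2-ynal | C[Si](C)(C)C#CC=O | starting material
2 | 3-methylbuta-1,2-diene | CC(C)=C=C | starting material
3 | B-(3-methylbut-2-en-1-yl)diisopinocampheylborane, from (+)-Ipc2BH (prenylborane) | CC(C)=CCB([C@H]1C[C@H]2C[C@@H]([C@@H]1C)C2(C)C)[C@H]1C[C@H]2C[C@@H]([C@@H]1C)C2(C)C | intermediate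
4 | (3R)-4,4-dimethyl-1-(trimethylsilyl)hex-5-en-1-yn-3-yl diisopinocampheylborinate (borinate) | C[Si](C)(C)C#C[C@H](OB([C@H]1C[C@H]2C[C@@H]([C@@H]1C)C2(C)C)[C@H]1C[C@H]2C[C@@H]([C@@H]1C)C2(C)C)C(C)(C)C=C | intermediate
5 | (3R)-4,4-dimethyl-1-(trimethylsilyl)hex-5-en-1-yn-3-ol (silyl carbinol) | C[Si](C)(C)C#C[C@H](O)C(C)(C)C=C | intermediate
6 | (3S)-4,4-dimethylhex-5-en-1-yn-3-ol | C#C[C@H](O)C(C)(C)C=C | intermediate
7 | dichloroacetyl chloride | ClC(Cl)C(Cl)=O | starting material
8 | (3S)-4,4-dimethylhex-5-en-1-yn-3-yl dichloroacetate | C#C[C@H](OC(=O)C(Cl)Cl)C(C)(C)C=C | intermediate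
9 | (3S,6S,7aR)-3,6-dichloro-7,7-dimethyl-5,6,7,7a-tetrahydro-1-benzofuran-2(3H)-one (3-Cl trans to 7a-H; 6-Cl trans to the ring oxygen at C7a) | O=C1O[C@@H]2C(C)(C)[C@@H](Cl)CC=C2[C@@H]1Cl | intermediate
10 | (1R,5S)-5-chloro-2-[(1S)-1-chloro-2-hydroxyethyl]-6,6-dimethylcyclohex-2-en-1-ol (OH trans to ring Cl) | OC[C@@H](Cl)C1=CC[C@H](Cl)C(C)(C)[C@H]1O | intermediate
11 | (5S)-5-chloro-2-[(1S)-1-chloro-2-hydroxyethyl]-6,6-dimethylcyclohex-2-en-1-one | OC[C@@H](Cl)C1=CC[C@H](Cl)C(C)(C)C1=O | intermediate
12 | (1S,5S)-5-chloro-2-[(1S)-1-chloro-2-hydroxyethyl]-6,6-dimethylcyclohex-2-en-1-ol (OH cis to ring Cl) | OC[C@@H](Cl)C1=CC[C@H](Cl)C(C)(C)[C@@H]1O | intermediate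
13 | (4S,6R)-6-bromo-1-[(1S)-2-bromo-1-chloroethyl]-4-chloro-5,5-dimethylcyclohex-1-ene | CC1(C)[C@@H](Cl)CC=C([C@H](Cl)CBr)[C@@H]1Br | target

## Step count, longest linear sequence, risks and fallbacks

Total step count: 7. Longest linear sequence: 7 steps (1 and 2 to 13).

**Step 3 (radical cascade).** This step is unprecedented as a whole and is the main risk.
- The ester must reach its less stable rotamer before the 5-exo-dig closure.
- The terminal alkyne may bind monovalent copper.
- The vinyl radical may take chlorine before it cyclizes, or close 5-exo.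
- The facial control at C1' rests on a modest steric preference, and 9 has an acidic hydrogen at C1' next to the ring double bond.

Fallback, from 6 back to 9: acylation of 6 with trichloroacetyl chloride gives (3S)-4,4-dimethylhex-5-en-1-yn-3-yl trichloroacetate F1. The same CuCl/tris(2-pyridylmethyl)amine cascade then starts from the far more easily activated CCl3 group, the classic substrate class, and gives (6S,7aR)-3,3,6-trichloro-7,7-dimethyl-5,6,7,7a-tetrahydro-1-benzofuran-2(3H)-one F2, which has no acidic hydrogen at C1'. Zinc in acetic acid then removes one of the geminal chlorines, and protonation of the zinc enolate on the ring face that carries the C6 hydrogen gives 9. The C1' centre is thus set in a separate step and no longer in the cyclization.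

**Step 7 (double bromination).** C6 is allylic but neopentyl-like, so direct displacement may be slow. Attack of bromide at C2 with allylic shift, ionization, or closure of the 1,4-diol to a cyclic ether may compete. Partial loss of configuration would give the C6 epimer.

Fallback, from 12 back to 13, using thermodynamic instead of kinetic control: the crude bromide mixture, including (4S,6S)-6-bromo-1-[(1S)-2-bromo-1-chloroethyl]-4-chloro-5,5-dimethylcyclohex-1-ene F6, is stirred with LiBr in acetone. Allylic bromide exchange should then converge on 13, whose pseudo-axial C6–Br avoids the strain against the C1 side chain and sits trans to the equatorial C4–Cl, whereas F6 must place bromine equatorial or both halogens syn-diaxial.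

**Step 5 (allylic oxidation).** The hindered carbinol may react slowly. Enone 11 carries a chloride on the carbon attached to the enone α-position and a free primary hydroxyl, so loss of HCl, hemiketal formation or epoxide closure can erode it.

Fallback, from 10 to 13, with the primary position turned into its final bromide before the redox inversion: one equivalent of PPh3/CBr4 at −20 °C converts only the primary hydroxyl of 10 and gives (1R,5S)-2-[(1S)-2-bromo-1-chloroethyl]-5-chloro-6,6-dimethylcyclohex-2-en-1-ol F3. Dess–Martin periodinane oxidizes this to (5S)-2-[(1S)-2-bromo-1-chloroethyl]-5-chloro-6,6-dimethylcyclohex-2-en-1-one F4. NaBH4/CeCl3·7H2O reduces F4, with the same facial sense as in step 6, to (1S,5S)-2-[(1S)-2-bromo-1-chloroethyl]-5-chloro-6,6-dimethylcyclohex-2-en-1-ol F5. A second Appel bromination with inversion at C6 gives 13.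

## Further compounds

F1 | step 3 | (3S)-4,4-dimethylhex-5-en-1-yn-3-yl trichloroacetate | C#C[C@H](OC(=O)C(Cl)(Cl)Cl)C(C)(C)C=C
F2 | step 3 | (6S,7aR)-3,3,6-trichloro-7,7-dimethyl-5,6,7,7a-tetrahydro-1-benzofuran-2(3H)-one | O=C1O[C@@H]2C(C)(C)[C@@H](Cl)CC=C2C1(Cl)Cl
F3 | step 5 | (1R,5S)-2-[(1S)-2-bromo-1-chloroethyl]-5-chloro-6,6-dimethylcyclohex-2-en-1-ol | BrC[C@@H](Cl)C1=CC[C@H](Cl)C(C)(C)[C@H]1O
F4 | step 5 | (5S)-2-[(1S)-2-bromo-1-chloroethyl]-5-chloro-6,6-dimethylcyclohex-2-en-1-one | BrC[C@@H](Cl)C1=CC[C@H](Cl)C(C)(C)C1=O
F5 | step 5 | (1S,5S)-2-[(1S)-2-bromo-1-chloroethyl]-5-chloro-6,6-dimethylcyclohex-2-en-1-ol | BrC[C@@H](Cl)C1=CC[C@H](Cl)C(C)(C)[C@@H]1O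
F6 | step 7 | (4S,6S)-6-bromo-1-[(1S)-2-bromo-1-chloroethyl]-4-chloro-5,5-dimethylcyclohex-1-ene | BrC[C@@H](Cl)C1=CC[C@H](Cl)C(C)(C)[C@@H]1Br
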